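## Retrosynthetic overview

1. The target is disconnected by a 1,2-benzyl shift (C2→C3, α-ketol / intramolecular benzilic-ester type) to the isomeric hemiketal 2-hydroxy-2,4-dibenzyl-3-oxotetrahydrofuran. The shift creates the lactone C=O and the tertiary carbinol, and is meant to set both stereocentres by dynamic kinetic resolution.
2. The hemiketal comes from C2 oxygenation (Rubottom) of 2,4-dibenzyl-dihydrofuran-3-one, which comes from hydrogenation of the 2,4-bis(arylidene)dihydrofuran-3-one.
3. The bis(arylidene) ketone comes from a double Claisen–Schmidt condensation of dihydrofuran-3(2H)-one with two vanillin.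
4. Vanillin comes from guaiacol and glyoxylic acid; guaiacol comes from catechol and MeI.
5. No ring is built: both arenes come from catechol, and the oxolane ring is bought as dihydrofuran-3(2H)-one and turned from a 3-furanone into the γ-lactone in the key step.

Assumption: the SMILES is read as (3S,4R), i.e. the two benzyl groups are cis (3-OH syn to H-4); glyoxylic acid is used as its 50% aqueous solution.

## Route

Step 1
Reactants: 1 catechol (benzene-1,2-diol)
Product: 2 guaiacol (2-methoxyphenol)
Conditions: MeI (1.0 equiv), K2CO3 (1.0 equiv), acetone, reflux; 1 in 1.5-fold excess (recovered)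
Reagents that add atoms: iodomethane, CI
Why: Williamson mono-O-methylation of the catechol mono-anion, with over-methylation held down by the excess of 1 (veratrole removed by base extraction, 1 by distillation); no stereocentre.

Step 2
Reactants: 2 guaiacol; 3 glyoxylic acid
Product: 6 vanillin (4-hydroxy-3-methoxybenzaldehyde), via vanillylmandelic acid 4 (not isolated), via vanilloylformic acid 5 (not isolated)
Conditions: NaOH aq, 30 °C; then CuSO4 (cat.), O2, 95 °C; then H2SO4 to pH 2, 80 °C
Reagents that add atoms: none
Why: Hydroxyalkylation of the phenoxide para to O⁻ by glyoxylate (electrophilic aromatic substitution), Cu-catalysed aerobic oxidation to the aryl-glyoxylic acid and acid-induced decarboxylation (the technical vanillin sequence); the mandelic stereocentre is destroyed.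

Step 3
Reactants: 6 vanillin (2.1 equiv); 7 dihydrofuran-3(2H)-one
Product: 8 (2Z,4E)-2,4-bis(4-hydroxy-3-methoxybenzylidene)dihydrofuran-3(2H)-one
Conditions: pyrrolidine (30 mol %), AcOH (30 mol %), EtOH, 70 °C
Reagents that add atoms: none
Why: Double Claisen–Schmidt (crossed aldol) condensation at both α-CH2 groups under enamine/iminium catalysis, which tolerates the free phenols; the thermodynamic (2Z,4E) dienone should crystallise out; no stereocentre.

Step 4
Reactants: 8 (2Z,4E)-2,4-bis(4-hydroxy-3-methoxybenzylidene)dihydrofuran-3(2H)-one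
Product: 9 2,4-bis(4-hydroxy-3-methoxybenzyl)dihydrofuran-3(2H)-one (cis/trans mixture, racemic)
Conditions: H2 (1 atm), 10% Pd/C, EtOAc–MeOH, rt
Reagents that add atoms: none
Why: Heterogeneous catalytic hydrogenation of the two conjugated C=C bonds leaves ketone, ring ether and arenes intact; C2 and C4 form unselectively, which is harmless because C2 is planarised in step 5 and C4 is re-set in step 6.

Step 5
Reactants: 9 2,4-bis(4-hydroxy-3-methoxybenzyl)dihydrofuran-3(2H)-one
Product: 12 2-hydroxy-2,4-bis(4-hydroxy-3-methoxybenzyl)dihydrofuran-3(2H)-one (equilibrating hemiketal mixture), via tris-TMS enol ether 10 (not isolated), via 2-silyloxy ketone 11 (not isolated)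
Conditions: TMSOTf (3.3 equiv), Et3N (4 equiv), CH2Cl2, 0 °C to rt, pentane trituration; DMDO, acetone–CH2Cl2, −40 °C; citric acid (cat.), MeOH, 0 °C
Reagents that add atoms: dimethyldioxirane, CC1(C)OO1; trimethylsilyl triflate, C[Si](C)(C)OS(=O)(=O)C(F)(F)F (its silyl groups are in 10 and 11 only)
Why: Rubottom oxidation: equilibrating silylation gives the enol ether towards C2 (a C2=C3 bond conjugated with the ring oxygen, as 2,3-dihydrofurans are favoured over 2,5-dihydrofurans) while masking both phenols, DMDO epoxidises this electron-rich alkene, and mild methanolysis releases the hemiketal; C2 is a labile hemiketal centre (ring–chain tautomerism), so nothing has to be controlled here.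

Step 6
Reactants: 12 2-hydroxy-2,4-bis(4-hydroxy-3-methoxybenzyl)dihydrofuran-3(2H)-one
Product: 13 (3S,4R)-3-hydroxy-3,4-bis(4-hydroxy-3-methoxybenzyl)dihydrofuran-2(3H)-one
Conditions: Cu(OTf)2 (10 mol %), tBu-box (11 mol %, whichever enantiomer gives the drawn configuration), 2,6-lutidine (20 mol %), 4 Å MS, CH2Cl2–THF 4:1, 0 °C to rt, Ar
Reagents that add atoms: none
Why: Proposed new method: a catalytic enantio- and diastereoconvergent α-ketol (intramolecular benzilic-ester) rearrangement in which the Cu(II)–bis(oxazoline) chelates the hemiketal O–H and the C3 ketone, lutidine shuttles the proton, and the C2 benzyl shifts suprafacially to C3 while C2 collapses to the lactone carbonyl (irreversible: ketone + hemiketal → ester + tertiary alcohol); because C2 (ring–chain tautomerism) and C4 (enolisation of the 1,2-dicarbonyl form) interconvert faster than the shift, the catalyst is expected to select the (2R)-hemiketal whose benzyl migrates on the ligand-free face (sets 3S) and the C4 epimer whose benzyl avoids the ligand-shielded O–Cu–O face and so lies syn to the migrating group (sets 4R, cis-dibenzyl); the closest known reaction types are chiral-Lewis-acid-catalysed enantioselective α-ketol rearrangements of tertiary α-hydroxy ketones and the alkoxide-mediated benzilic ester rearrangement.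

## Compound list

1 | catechol (benzene-1,2-diol) | Oc1ccccc1O | starting material
2 | guaiacol (2-methoxyphenol) | COc1ccccc1O | intermediate
3 | glyoxylic acid | O=CC(=O)O | starting material
4 | vanillylmandelic acid (2-hydroxy-2-(4-hydroxy-3-methoxyphenyl)acetic acid, racemic) | COc1cc(C(O)C(=O)O)ccc1O | intermediate (not isolated)
5 | vanilloylformic acid (2-(4-hydroxy-3-methoxyphenyl)-2-oxoacetic acid) | COc1cc(C(=O)C(=O)O)ccc1O | intermediate (not isolated)
6 | vanillin (4-hydroxy-3-methoxybenzaldehyde) | COc1cc(C=O)ccc1O | intermediate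
7 | dihydrofuran-3(2H)-one | O=C1CCOC1 | starting material
8 | (2Z,4E)-2,4-bis(4-hydroxy-3-methoxybenzylidene)dihydrofuran-3(2H)-one | O=C1/C(=C/c2ccc(O)c(OC)c2)CO/C1=C\c1ccc(O)c(OC)c1 | intermediate
9 | 2,4-bis(4-hydroxy-3-methoxybenzyl)dihydrofuran-3(2H)-one (cis/trans mixture, racemic) | COc1cc(CC2COC(Cc3ccc(O)c(OC)c3)C2=O)ccc1O | intermediate
10 | 2,4-bis[3-methoxy-4-(trimethylsilyloxy)benzyl]-3-(trimethylsilyloxy)-4,5-dihydrofuran (racemic) | COc1cc(CC2COC(Cc3ccc(O[Si](C)(C)C)c(OC)c3)=C2O[Si](C)(C)C)ccc1O[Si](C)(C)C | intermediate (not isolated)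
11 | 2,4-bis[3-methoxy-4-(trimethylsilyloxy)benzyl]-2-(trimethylsilyloxy)dihydrofuran-3(2H)-one (diastereomer mixture, racemic) | COc1cc(CC2COC(Cc3ccc(O[Si](C)(C)C)c(OC)c3)(O[Si](C)(C)C)C2=O)ccc1O[Si](C)(C)C | intermediate (not isolated)
12 | 2-hydroxy-2,4-bis(4-hydroxy-3-methoxybenzyl)dihydrofuran-3(2H)-one (equilibrating mixture of stereoisomers) | COc1cc(CC2COC(O)(Cc3ccc(O)c(OC)c3)C2=O)ccc1O | intermediate
13 | (3S,4R)-3-hydroxy-3,4-bis(4-hydroxy-3-methoxybenzyl)dihydrofuran-2(3H)-one | COc1cc(C[C@@H]2COC(=O)[C@]2(O)Cc2ccc(O)c(OC)c2)ccc1O | target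

## Step count and risks

Total step count: 6. Longest linear sequence: 6 steps (1 → 2 → 6 → 8 → 9 → 12 → 13).

The three steps most likely to fail:

**Step 6 (the proposed new rearrangement).** The risks are no turnover, low ee, or formation of the trans-dibenzyl series, since without the ligand the benzyl would be expected to migrate anti to the C4 substituent. The sense of induction of the ligand is not known in advance; the enantiomer that leads to the (3S,4R) lactone is assigned by a test reaction. The fallback uses known chemistry, sets out from 12 and comes back at 13. The shift is run without a chiral catalyst under classical benzilic-ester conditions (NaOMe, 3.3 equiv, MeOH–THF, 0 °C, then AcOH). This gives the racemic cis-lactone rac-(3S,4R)-3-hydroxy-3,4-bis(4-hydroxy-3-methoxybenzyl)dihydrofuran-2(3H)-one F1 together with the racemic trans-lactone rac-(3S,4S)-3-hydroxy-3,4-bis(4-hydroxy-3-methoxybenzyl)dihydrofuran-2(3H)-one F2. F1 is separated from F2 on silica and resolved by preparative chiral SFC (immobilised amylose phase, CO2/MeOH) to give 13. This replaces catalyst control by separation and resolution.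

**Step 5 (C2-selective oxygenation next to two electron-rich phenols).** The risks are the wrong enol ether regiochemistry or arene oxidation. The fallback sets out from 8 and comes back at 12, and fixes the regiochemistry by the position of an alkene instead of by enolisation. OsO4 (cat.)/NMO dihydroxylates the electron-rich enol-ether C2=CH bond of 8 to the hemiketal diol 2-hydroxy-2-[hydroxy(4-hydroxy-3-methoxyphenyl)methyl]-4-[(E)-4-hydroxy-3-methoxybenzylidene]dihydrofuran-3(2H)-one F3. Hydrogenation (H2, Pd/C, EtOAc, trace AcOH) then removes the p-hydroxybenzylic OH and saturates the C4 alkene to give 12.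

**Step 3 (double condensation on the sensitive 3-oxotetrahydrofuran with a free-phenol aldehyde).** The risks are mono-condensation or ring opening by β-alkoxy elimination. The fallback sets out from 6 (with 7) and comes back at 9, switching to a protected, base-mediated route. 6 is benzylated (BnBr, K2CO3, DMF) to 4-(benzyloxy)-3-methoxybenzaldehyde F4. Classical Claisen–Schmidt condensation with 7 (KOH cat., EtOH, 0 °C to rt) gives (2Z,4E)-2,4-bis[4-(benzyloxy)-3-methoxybenzylidene]dihydrofuran-3(2H)-one F5. The hydrogenation conditions of step 4 (H2, Pd/C) then saturate both alkenes and cleave both benzyl ethers in one operation to give 9.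

## Further compounds

F1 | step 6 | rac-(3S,4R)-3-hydroxy-3,4-bis(4-hydroxy-3-methoxybenzyl)dihydrofuran-2(3H)-one (racemic cis-lactone) | COc1cc(C[C@@H]2COC(=O)[C@]2(O)Cc2ccc(O)c(OC)c2)ccc1O.COc1cc(C[C@H]2COC(=O)[C@@]2(O)Cc2ccc(O)c(OC)c2)ccc1O
F2 | step 6 | rac-(3S,4S)-3-hydroxy-3,4-bis(4-hydroxy-3-methoxybenzyl)dihydrofuran-2(3H)-one (racemic trans-lactone) | COc1cc(C[C@H]2COC(=O)[C@]2(O)Cc2ccc(O)c(OC)c2)ccc1O.COc1cc(C[C@@H]2COC(=O)[C@@]2(O)Cc2ccc(O)c(OC)c2)ccc1O
F3 | step 5 | 2-hydroxy-2-[hydroxy(4-hydroxy-3-methoxyphenyl)methyl]-4-[(E)-4-hydroxy-3-methoxybenzylidene]dihydrofuran-3(2H)-one (racemic diol) | COc1cc(/C=C2\COC(O)(C(O)c3ccc(O)c(OC)c3)C2=O)ccc1O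
F4 | step 3 | 4-(benzyloxy)-3-methoxybenzaldehyde | COc1cc(C=O)ccc1OCc1ccccc1
F5 | step 3 | (2Z,4E)-2,4-bis[4-(benzyloxy)-3-methoxybenzylidene]dihydrofuran-3(2H)-one | O=C1/C(=C/c2ccc(OCc3ccccc3)c(OC)c2)CO/C1=C\c1ccc(OCc2ccccc2)c(OC)c1
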